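**Plan** (labdane numbering: ring A = C1–C5, C10; ring B = C5–C10; chain C11–C16; C17 on C8, C18/C19 on C4, C20 on C10)
1. Retrosynthesis: the Z-cinnamate C=C and the C15–O acyl bond are cut first. One retro-step then opens C9–C10 and C4–C5 and returns a sulfonyl group to C7. The last cut is C6–C7.
2. Forward: a West C10 half from (S)-epichlorohydrin and an East C10 half from (S)-citronellol are joined at C6–C7 by allyl sulfone alkylation. One hydrogen-atom-transfer radical cascade then closes ring A and, last, ring B, and the ester is built at the end.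
3. Enabling feature: C4, C10 and C8 are fully substituted and lie 1,5 to one another, so each closure is 6-endo and passes on a tertiary radical. The ring alkene C7=C8 starts at the carbon where the last radical lands, so the sulfone on C7, the same one that made C6–C7, leaves as a radical, fixes the alkene position and erases the C7 epimer mixture.
4. Stereochemistry: C2 comes from epichlorohydrin and C13 from citronellol. C5, C10 and C9 are relayed from C2, whose silyl ether lies 1,3 to C4 and C10 and must sit equatorial in the chair–chair array, together with the two E alkenes. The Z alkene comes from a diaryl phosphonate HWE.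

Key step: step 11

Assumption: compound 14 is carried forward as the mixture of its two C7 epimers, and all reagents named with SMILES are purchased.

**Step 1**
Reactants: 1 (S)-epichlorohydrin
Product: 2 (S)-1-chloro-4-methylpent-4-en-2-ol
Conditions: CH2=C(CH3)MgBr, CuI (10 mol %), THF, −40 → 0 °C
Reagents that add atoms: isopropenylmagnesium bromide, C=C(C)[Mg]Br
Why: The copper-catalysed Grignard opening attacks the unsubstituted epoxide carbon (SN2), so the C–O stereocentre (future C2) is not touched and the chloride is kept for the next step.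

**Step 2**
Reactants: 2 (S)-1-chloro-4-methylpent-4-en-2-ol
Product: 4 (S)-6-methylhept-6-en-1-yn-4-ol, via (S)-2-(2-methylallyl)oxirane 3 (not isolated)
Conditions: HC≡CLi·H2NCH2CH2NH2 (3 equiv), DMSO, 0 °C → rt
Reagents that add atoms: lithium acetylide (ethylenediamine complex), [Li]C#C
Why: One equivalent of acetylide acts as base and closes the chlorohydrin to the terminal epoxide, and a second opens it at the CH2 end (standard acetylide epoxide opening), so no bond to C2 is broken.

**Step 3**
Reactants: 4 (S)-6-methylhept-6-en-1-yn-4-ol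
Product: 5 (S)-tert-butyldimethyl[(6-methylhept-6-en-1-yn-4-yl)oxy]silane
Conditions: TBSCl, imidazole, DMF, rt
Reagents that add atoms: tert-butyldimethylsilyl chloride, CC(C)(C)[Si](C)(C)Cl
Why: This is a standard silylation of a secondary alcohol, and the bulky ether later serves as the equatorial anchor of the cascade.

**Step 4**
Reactants: 5 (S)-tert-butyldimethyl[(6-methylhept-6-en-1-yn-4-yl)oxy]silane
Product: 7 (2E,5S)-5-(tert-butyldimethylsilyloxy)-3,7-dimethylocta-2,7-dien-1-ol, via (E)-alkenyl(dimethyl)alane 6 (not isolated)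
Conditions: Me3Al, Cp2ZrCl2 (25 mol %), CH2Cl2, 0 °C → rt; volatiles off; n-BuLi, THF–hexane, −30 °C; (CH2O)n, rt
Reagents that add atoms: trimethylaluminium, C[Al](C)C; paraformaldehyde (as formaldehyde), C=O
Why: The Negishi carboalumination adds CH3 and Al syn, with CH3 on the inner alkyne carbon, which fixes the E C5=C10 alkene while the 1,1-disubstituted alkene stays inert; the alane activated by n-BuLi is then hydroxymethylated with retention.

**Step 5**
Reactants: 7 (2E,5S)-5-(tert-butyldimethylsilyloxy)-3,7-dimethylocta-2,7-dien-1-ol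
Product: 8 (2E,5S)-1-bromo-5-(tert-butyldimethylsilyloxy)-3,7-dimethylocta-2,7-diene
Conditions: CBr4, PPh3, CH2Cl2, 0 °C
Reagents that add atoms: carbon tetrabromide, BrC(Br)(Br)Br
Why: The Appel reaction converts a primary allylic alcohol under neutral conditions without allylic shift and leaves the silyl ether intact.

**Step 6**
Reactants: 9 (S)-citronellol
Product: 10 (S)-citronellyl 4-methoxybenzyl ether
Conditions: NaH, PMBCl, n-Bu4NI (cat.), THF–DMF, 0 °C → rt
Reagents that add atoms: 4-methoxybenzyl chloride, COc1ccc(CCl)cc1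
Why: A Williamson ether synthesis gives a group that withstands n-BuLi and radical conditions and is orthogonal to the silyl ether; C13 is not involved.

**Step 7**
Reactants: 10 (S)-citronellyl 4-methoxybenzyl ether
Product: 11 (2E,6S)-8-(4-methoxybenzyloxy)-2,6-dimethyloct-2-en-1-ol
Conditions: SeO2 (cat.), t-BuOOH, salicylic acid (cat.), CH2Cl2, 0 °C → rt
Reagents that add atoms: tert-butyl hydroperoxide, CC(C)(C)OO; selenium dioxide (catalytic oxygen carrier), O=[Se]=O
Why: The selenium dioxide allylic oxidation (ene reaction, then [2,3]-shift) attacks the E methyl group of a trisubstituted alkene, so the future C7 is oxidised and C8=C9 stays E.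

**Step 8**
Reactants: 11 (2E,6S)-8-(4-methoxybenzyloxy)-2,6-dimethyloct-2-en-1-ol
Product: 12 (2E,6S)-1-bromo-8-(4-methoxybenzyloxy)-2,6-dimethyloct-2-ene
Conditions: CBr4, PPh3, CH2Cl2, 0 °C
Reagents that add atoms: carbon tetrabromide, BrC(Br)(Br)Br
Why: The Appel reaction gives the primary allylic bromide with retention of the alkene geometry.

**Step 9**
Reactants: 12 (2E,6S)-1-bromo-8-(4-methoxybenzyloxy)-2,6-dimethyloct-2-ene
Product: 13 (2E,6S)-8-(4-methoxybenzyloxy)-2,6-dimethyloct-2-enyl phenyl sulfone
Conditions: PhSO2Na, DMF, rt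
Reagents that add atoms: sodium benzenesulfinate, [Na+].[O-]S(=O)c1ccccc1
Why: SN2 S-alkylation of the soft sulfinate at the primary allylic carbon gives the E allyl sulfone.

**Step 10**
Reactants: 13 (2E,6S)-8-(4-methoxybenzyloxy)-2,6-dimethyloct-2-enyl phenyl sulfone; 8 (2E,5S)-1-bromo-5-(tert-butyldimethylsilyloxy)-3,7-dimethylocta-2,7-diene
Product: 14 (4S,6E,10E,14S)-4-(tert-butyldimethylsilyloxy)-16-(4-methoxybenzyloxy)-2,6,10,14-tetramethyl-9-(phenylsulfonyl)hexadeca-1,6,10-triene (both epimers at the sulfonyl carbon, C7)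
Conditions: n-BuLi, THF–DMPU, −78 °C; then 8, −78 → −20 °C
Reagents that add atoms: none
Why: The classical α-alkylation of a lithiated allyl sulfone with an allylic bromide forms C6–C7 with both E alkenes intact, and the new C7 centre forms without control, which is harmless because step 11 erases it.

**Step 11**
Reactants: 14 acyclic triene sulfone (C7 epimer mixture)
Product: 15 (13S)-2α-(tert-butyldimethylsilyloxy)-15-(4-methoxybenzyloxy)labd-7-ene
Conditions: Fe(acac)3 (30 mol %), PhSiH3 (slow addition), Na2HPO4, EtOH–THF (0.01 M), 60 °C, argon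
Reagents that add atoms: none
Why: Proposed new method: an Fe–H species formed from Fe(acac)3 and PhSiH3 transfers H• to the CH2 terminus of the isopropenyl group, the tertiary C4 radical closes ring A by 6-endo-trig attack on C5, the resulting tertiary C10 radical closes ring B by 6-endo-trig attack on C9, and the tertiary C8 radical, which stands β to the C7–S bond, expels PhSO2• to leave C7=C8, after which Fe(II) reduces PhSO2• to sulfinate and Fe(III) re-enters the cycle. The closest known reaction types are MHAT-initiated radical bicyclisations of acyclic, also oxygenated, polyenes to trans-decalins (ended on arenes or acceptor alkenes) and the radical addition–fragmentation of allyl sulfones (SH2′ allylation), and what is new is their union with the allyl sulfone lying inside the ring that forms. Both closures prefer 6-endo over 5-exo because the inner alkene carbons (C10, then C8) carry methyl groups, so exo attack would join two fully substituted carbons and leave a secondary radical. C5 is set in a chair-like ring A transition state in which the C2 silyl ether is equatorial (axial it would clash 1,3 with a C4 methyl and with C20) and the E C5=C10 alkene holds C6 equatorial; C10 is set because ring B then closes chair-like from equatorial C6, which gives the trans-decalin with axial C20; C9 is set by the E C8=C9 alkene, which holds C11 equatorial (9α-H). The step needs chemoselective initiation, secured by the single 1,1-disubstituted alkene (trisubstituted alkenes accept H• far more slowly), and regiospecific termination, secured by the weak C7–S bond, whose scission should outrun loss of H from C17 or C9. Both C7 epimers of 14 converge on 15 because C7 becomes sp2, and C2 and C13 are not touched.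

**Step 12**
Reactants: 15 (13S)-2α-(tert-butyldimethylsilyloxy)-15-(4-methoxybenzyloxy)labd-7-ene
Product: 16 (13S)-2α-(tert-butyldimethylsilyloxy)labd-7-en-15-ol
Conditions: DDQ, CH2Cl2–pH 7 buffer, 0 °C
Reagents that add atoms: none
Why: Oxidative PMB cleavage (hydride abstraction at the electron-rich benzylic position, then hydrolysis) is orthogonal to the silyl ether and to the hindered trisubstituted alkene.

**Step 13**
Reactants: 16 (13S)-2α-(tert-butyldimethylsilyloxy)labd-7-en-15-ol
Product: 17 (13S)-2α-(tert-butyldimethylsilyloxy)labd-7-en-15-yl bromoacetate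
Conditions: BrCH2COBr, pyridine, CH2Cl2, 0 °C
Reagents that add atoms: bromoacetyl bromide, O=C(Br)CBr
Why: This is a simple O-acylation of the only free (primary) alcohol by an acid bromide.

**Step 14**
Reactants: 17 (13S)-2α-(tert-butyldimethylsilyloxy)labd-7-en-15-yl bromoacetate
Product: 18 (13S)-2α-(tert-butyldimethylsilyloxy)labd-7-en-15-yl (diphenoxyphosphoryl)acetate
Conditions: (PhO)2P(O)H, Et3N, CH2Cl2, 0 °C → rt
Reagents that add atoms: diphenyl phosphite, O=[PH](Oc1ccccc1)Oc1ccccc1
Why: In the Michaelis–Becker reaction the phosphite anion displaces the activated α-bromide and delivers the diaryl phosphonoacetate on the intact ester.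

**Step 15**
Reactants: 18 (13S)-2α-(tert-butyldimethylsilyloxy)labd-7-en-15-yl (diphenoxyphosphoryl)acetate; 19 4-(tert-butyldimethylsilyloxy)benzaldehyde
Product: 20 (13S)-2α-(tert-butyldimethylsilyloxy)labd-7-en-15-yl (Z)-3-[4-(tert-butyldimethylsilyloxy)phenyl]acrylate
Conditions: NaH, THF, 0 °C; then 19, −78 → −20 °C, exclusion of light
Reagents that add atoms: none
Why: In the Z-selective Horner–Wadsworth–Emmons reaction (Ando modification) the electron-poor aryloxy groups make the kinetically formed adduct collapse before it equilibrates, which gives the Z enoate.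

**Step 16**
Reactants: 20 bis-silyl (Z)-ester
Product: 21 (13S)-2α-hydroxylabd-7-en-15-yl (Z)-4-hydroxycinnamate (target)
Conditions: HF·pyridine, pyridine, THF, 0 °C → rt, exclusion of light
Reagents that add atoms: none
Why: Fluoride-driven cleavage removes the aryl and the secondary silyl ether under buffered conditions that should neither isomerise the Z enoate nor move the C7=C8 alkene.

**Compound list**
1 | (S)-epichlorohydrin | ClC[C@@H]1CO1 | starting material
2 | (S)-1-chloro-4-methylpent-4-en-2-ol | C=C(C)C[C@H](O)CCl | intermediate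
3 | (S)-2-(2-methylallyl)oxirane | C=C(C)C[C@H]1CO1 | intermediate
4 | (S)-6-methylhept-6-en-1-yn-4-ol | C=C(C)C[C@H](O)CC#C | intermediate
5 | (S)-tert-butyldimethyl[(6-methylhept-6-en-1-yn-4-yl)oxy]silane | C=C(C)C[C@H](O[Si](C)(C)C(C)(C)C)CC#C | intermediate
6 | (E)-alkenyl(dimethyl)alane from 5 | C=C(C)C[C@H](O[Si](C)(C)C(C)(C)C)C/C(C)=C/[Al](C)C | intermediate
7 | (2E,5S)-5-(tert-butyldimethylsilyloxy)-3,7-dimethylocta-2,7-dien-1-ol | C=C(C)C[C@H](O[Si](C)(C)C(C)(C)C)C/C(C)=C/CO | intermediate
8 | (2E,5S)-1-bromo-5-(tert-butyldimethylsilyloxy)-3,7-dimethylocta-2,7-diene | C=C(C)C[C@H](O[Si](C)(C)C(C)(C)C)C/C(C)=C/CBr | intermediate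
9 | (S)-citronellol | CC(C)=CCC[C@H](C)CCO | starting material
10 | (S)-citronellyl 4-methoxybenzyl ether | CC(C)=CCC[C@H](C)CCOCc1ccc(OC)cc1 | intermediate
11 | (2E,6S)-8-(4-methoxybenzyloxy)-2,6-dimethyloct-2-en-1-ol | OC/C(C)=C/CC[C@H](C)CCOCc1ccc(OC)cc1 | intermediate
12 | (2E,6S)-1-bromo-8-(4-methoxybenzyloxy)-2,6-dimethyloct-2-ene | BrC/C(C)=C/CC[C@H](C)CCOCc1ccc(OC)cc1 | intermediate
13 | (2E,6S)-8-(4-methoxybenzyloxy)-2,6-dimethyloct-2-enyl phenyl sulfone | O=S(=O)(c1ccccc1)C/C(C)=C/CC[C@H](C)CCOCc1ccc(OC)cc1 | intermediate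
14 | acyclic triene sulfone (C7 epimer mixture) | C=C(C)C[C@H](O[Si](C)(C)C(C)(C)C)C/C(C)=C/CC(S(=O)(=O)c1ccccc1)/C(C)=C/CC[C@H](C)CCOCc1ccc(OC)cc1 | intermediate
15 | (13S)-2α-(tert-butyldimethylsilyloxy)-15-(4-methoxybenzyloxy)labd-7-ene | CC1=CC[C@H]2C(C)(C)C[C@H](O[Si](C)(C)C(C)(C)C)C[C@]2(C)[C@H]1CC[C@H](C)CCOCc1ccc(OC)cc1 | intermediate
16 | (13S)-2α-(tert-butyldimethylsilyloxy)labd-7-en-15-ol | CC1=CC[C@H]2C(C)(C)C[C@H](O[Si](C)(C)C(C)(C)C)C[C@]2(C)[C@H]1CC[C@H](C)CCO | intermediate
17 | bromoacetate of 16 | CC1=CC[C@H]2C(C)(C)C[C@H](O[Si](C)(C)C(C)(C)C)C[C@]2(C)[C@H]1CC[C@H](C)CCOC(=O)CBr | intermediate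
18 | (diphenoxyphosphoryl)acetate of 16 | CC1=CC[C@H]2C(C)(C)C[C@H](O[Si](C)(C)C(C)(C)C)C[C@]2(C)[C@H]1CC[C@H](C)CCOC(=O)CP(=O)(Oc1ccccc1)Oc1ccccc1 | intermediate
19 | 4-(tert-butyldimethylsilyloxy)benzaldehyde | O=Cc1ccc(O[Si](C)(C)C(C)(C)C)cc1 | starting material
20 | bis-silyl (Z)-ester | CC1=CC[C@H]2C(C)(C)C[C@H](O[Si](C)(C)C(C)(C)C)C[C@]2(C)[C@H]1CC[C@H](C)CCOC(=O)/C=C\c1ccc(O[Si](C)(C)C(C)(C)C)cc1 | intermediate
21 | (13S)-2α-hydroxylabd-7-en-15-yl (Z)-4-hydroxycinnamate | CC1=CC[C@H]2C(C)(C)C[C@H](O)C[C@]2(C)[C@H]1CC[C@H](C)CCOC(=O)/C=C\c1ccc(O)cc1 | target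

**Step count:** 16 steps in total. The longest linear sequence is 12 steps (steps 1–5 and 10–16).

**Steps most likely to fail**

Step 11.
- Risk: the C4 or C10 radical may take up a second hydrogen or fall back to an isomerised alkene before it cyclises.
- Risk: sulfonyl radicals may shift the allyl sulfone or start a competing chain.
- Risk: the facial bias from C2 may be weak.
- Fallback: it uses known chemistry, sets out from 14 and returns at 15.
- Lithiation of 14 and oxidative desulfonylation with bis(trimethylsilyl) peroxide should give the acyclic 7-oxo triene F1.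
- The known MHAT-initiated reductive radical bicyclisation, ended by a polarity-matched Giese addition of the C10 radical to the enone carbon C9 (Fe(acac)3, PhSiH3, EtOH), should give the trans-fused labdan-7-one F2.
- Equilibrating enolisation towards C8 (KH, THF) and N-phenyltriflimide should give the tetrasubstituted enol triflate F3.
- Palladium-catalysed formate reduction (Pd(OAc)2, PPh3, HCO2H, n-Bu3N, DMF) then gives 15.

Step 15.
- Risk: Z selectivity may erode because the electron-rich aldehyde adds slowly and the adducts equilibrate, and the product may isomerise under base.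
- Fallback: it sets out from 16 and returns at 20.
- Steglich esterification of 16 with propiolic acid gives the labdenyl propiolate F4.
- Sonogashira coupling with tert-butyl(4-iodophenoxy)dimethylsilane (PdCl2(PPh3)2, CuI, K2CO3, THF) gives the aryl propiolate F5.
- Lindlar semihydrogenation adds H2 syn to the alkyne, spares the trisubstituted alkene and gives 20.

Step 4.
- Risk: carbometallation next to the silyloxy group may be sluggish.
- Risk: the Lewis-acidic aluminium may strip the silyl group.
- Risk: the alkenyl group may transfer poorly to formaldehyde.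
- Fallback: it sets out from 5 and returns at 7.
- Lithiation of 5 and paraformaldehyde give the propargylic alcohol F6.
- Hydroxyl-directed trans-hydroalumination with Red-Al followed by iodine gives the (Z)-3-iodo allylic alcohol F7.
- Me2CuLi replaces iodine by methyl with retention and gives 7 with the E geometry.

**Further compounds**
F1 | step 11 | (4S,6E,10E,14S)-4-(tert-butyldimethylsilyloxy)-16-(4-methoxybenzyloxy)-2,6,10,14-tetramethylhexadeca-1,6,10-trien-9-one | C=C(C)C[C@H](O[Si](C)(C)C(C)(C)C)C/C(C)=C/CC(=O)/C(C)=C/CC[C@H](C)CCOCc1ccc(OC)cc1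
F2 | step 11 | (13S)-2α-(tert-butyldimethylsilyloxy)-15-(4-methoxybenzyloxy)labdan-7-one (8α-methyl) | C[C@@H]1C(=O)C[C@H]2C(C)(C)C[C@H](O[Si](C)(C)C(C)(C)C)C[C@]2(C)[C@H]1CC[C@H](C)CCOCc1ccc(OC)cc1
F3 | step 11 | (13S)-2α-(tert-butyldimethylsilyloxy)-15-(4-methoxybenzyloxy)labd-7-en-7-yl triflate | CC1=C(OS(=O)(=O)C(F)(F)F)C[C@H]2C(C)(C)C[C@H](O[Si](C)(C)C(C)(C)C)C[C@]2(C)[C@H]1CC[C@H](C)CCOCc1ccc(OC)cc1
F4 | step 15 | (13S)-2α-(tert-butyldimethylsilyloxy)labd-7-en-15-yl propiolate | CC1=CC[C@H]2C(C)(C)C[C@H](O[Si](C)(C)C(C)(C)C)C[C@]2(C)[C@H]1CC[C@H](C)CCOC(=O)C#C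
F5 | step 15 | (13S)-2α-(tert-butyldimethylsilyloxy)labd-7-en-15-yl 3-[4-(tert-butyldimethylsilyloxy)phenyl]propiolate | CC1=CC[C@H]2C(C)(C)C[C@H](O[Si](C)(C)C(C)(C)C)C[C@]2(C)[C@H]1CC[C@H](C)CCOC(=O)C#Cc1ccc(O[Si](C)(C)C(C)(C)C)cc1
F6 | step 4 | (S)-5-(tert-butyldimethylsilyloxy)-7-methyloct-7-en-2-yn-1-ol | C=C(C)C[C@H](O[Si](C)(C)C(C)(C)C)CC#CCO
F7 | step 4 | (2Z,5S)-5-(tert-butyldimethylsilyloxy)-3-iodo-7-methylocta-2,7-dien-1-ol | C=C(C)C[C@H](O[Si](C)(C)C(C)(C)C)C/C(I)=C/CO
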